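1. The unit I counted time in was the clock: the first half-life of the forward step, 1/(2k·c), where k is the rate constant of two substrate joining into one target and c is the charge of substrate.

| flask | substrate | temperature | remark | time |
|---|---|---|---|---|
| grey | 0.0067 M | 10 °C | run made earlier |  |
| violet | 0.015 M | 43 °C | run made earlier |  |
| Monday's | 0.010 M | −5 °C |  | 40 min |
| Wednesday's | 0.010 M | 55 °C |  | 40 min |
| Sunday's | 0.010 M | 25 °C |  | 40 min |

- grey (time / min: target / %): 1.33: 1; 2.00: 3; 4.00: 3; 6.00: 10; 10.0: 15; 15.0: 27
- violet (time / min: target / %): 0.500: 14; 1.00: 27; 1.33: 26; 2.00: 37; 2.50: 36; 3.00: 38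

(standard deviation of a reading: 2 percentage points)

1. the best flask by amount of target, in percent of the substrate charged; "all alike" if 1.5 percentage points covers them all (Monday's / Wednesday's / Sunday's / all alike)
2. amount of target at the end, in percent of the substrate charged, Monday's
3. amount of target at the end, in percent of the substrate charged, Wednesday's
4. amount of target at the end, in percent of the substrate charged, Sunday's

- in percentages every species weighs as the substrate in it: one target counts as two

2. If substrate only joined forward, then after n clocks the target would stand at the share n/(1+n), so a reading gives n back. I took one reading from each run. Grey's 27% at 15.0 min read as k = 1.84 M⁻¹ min⁻¹, and violet's 27% at 1.00 min read as k = 12.3 M⁻¹ min⁻¹. Together they read as an activation energy of 42.9 kJ mol⁻¹.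

3. Violet's clock was 2.70 min. At its last reading, 3.00 min, a count of 1.11, the share formula gave 52.6% against 38% read, where a reading is good to 2 percentage points, so I took the formula as running too high at that count.

4. For Monday's, k came to 0.664 M⁻¹ min⁻¹ and the clock to 75.3 min. The time divided by the clock, the clock count 0.531, lay below that last count of violet's, so I committed to a target a little under the share of 34.7%. Sunday's count was 3.68 and Wednesday's 17.9, both beyond any count the readings covered, so I gave them no number.

5. The forecast gave Monday's 27%, Wednesday's 28% and Sunday's 45%, and named Sunday's best. Its Monday's figure lay below my share. Of Sunday's it said: “At 25 °C the kinetics are fast enough to reach the plateau.”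

6. The flasks gave Monday's 24.1%, Wednesday's 17.6% and Sunday's 32.1%, so Sunday's was best, as forecast. Sunday's target stood at 37.4% at 20.0 min and had fallen to 32.1% at 40.0 min, while side product rose from 25.8% to 43.1%. Those two moments stand at clock counts of 1.84 and 3.68, both above violet's last count of 1.11, so these are the counts to watch on a repeat.

    2 substrate ⇌ target (K = 330 M⁻¹, k = 4.30 M⁻¹ min⁻¹, Ea = 43.0 kJ mol⁻¹, ΔH = 34.0 kJ mol⁻¹)
    substrate + target → side product (k = 5.50 M⁻¹ min⁻¹, Ea = 40.0 kJ mol⁻¹)
    (constants at 25 °C)

7. The neighbour with 0.017 M of substrate, otherwise Monday's, has a count of 0.903, below violet's last count, so I expected a target a little under its share of 47.5%. It gave 30.3% of target, with 56.4% of the substrate left.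

Readings and results were computed with made-up constants.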